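The pyranone (ring C) of this flavonol places the C4 ketone directly beside the oxygen-bearing C3. This vicinal C=O/C–O array is an acyloin in disguise and is cut at C3–C4. In the forward sense, an N-heterocyclic carbene reverses the polarity of an aryl aldehyde (future C4), which then attacks a tethered aliphatic aldehyde (future C3). One operation forges C3–C4, closes ring C and sets the C4 ketone and the C3 hydroxyl. The precursor is a dialdehyde: 4-prenyloxybenzaldehyde whose 2-oxygen (future O1) bears a CH(3,4-dimethoxyphenyl)CHO unit (C2 and C3). Copper(II) oxidation of the ketol and tautomerisation then aromatise ring C and erase both stereocentres.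

Key step: step 6

Assumption: the target has no stereocentre and no stereogenic double bond (the prenyl alkene ends in two methyl groups). It is therefore achiral, no enantiomer can be chosen, and every chiral intermediate is carried as a racemate.

Design notes:
- **Choice of aldehyde.** It matters which formyl group the carbene turns into the nucleophile. An enaminol raised on the aliphatic aldehyde has the aryloxide on the neighbouring carbon as a leaving group and would fragment by internal redox. Catalyst and base are chosen to favour the aryl aldehyde.
- **Handling of the dialdehyde.** It carries a C–H flanked by aryl, aryloxy and formyl groups. It is therefore made from the storable diol without a trialkylamine and used the same day.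
- **Bromination.** The benzylic bromide is made through a silyl ketene acetal, because the dimethoxyarene invites ring bromination under other conditions.

Step 1
Reactants: 1 2,4-dihydroxybenzaldehyde; 2 prenyl bromide (1-bromo-3-methylbut-2-ene)
Product: 3 2-hydroxy-4-(3-methylbut-2-enyloxy)benzaldehyde
Conditions: K2CO3 (1.0 equiv), acetone, reflux
Reagents that add atoms: none
Why: Williamson ether synthesis, in which the 4-OH is the more acidic and more accessible phenol because the 2-OH is tied up in a hydrogen bond to the formyl oxygen, so one equivalent of weak base and the reactive allylic bromide should alkylate O4 selectively.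

Step 2
Reactants: 4 methyl 2-(3,4-dimethoxyphenyl)acetate
Product: 6 methyl 2-bromo-2-(3,4-dimethoxyphenyl)acetate (racemic), via silyl ketene acetal 5 (not isolated)
Conditions: LiHMDS, THF, −78 °C; TMSCl, −78 → 0 °C; then NBS, THF, −78 °C
Reagents that add atoms: N-bromosuccinimide, O=C1CCC(=O)N1Br (Br in 6); chlorotrimethylsilane, C[Si](C)(C)Cl (Me3Si in 5 only)
Why: Electrophilic α-bromination of a silyl ketene acetal, whose very nucleophilic carbon should take Br+ from NBS at −78 °C well before the dimethoxyarene ring does, which avoids both the ring bromination that threatens a Wohl–Ziegler reaction here and the self-alkylation of a free enolate; the new centre is racemic and is erased in step 7.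

Step 3
Reactants: 3 2-hydroxy-4-(3-methylbut-2-enyloxy)benzaldehyde; 6 methyl 2-bromo-2-(3,4-dimethoxyphenyl)acetate
Product: 7 methyl 2-(3,4-dimethoxyphenyl)-2-[2-formyl-5-(3-methylbut-2-enyloxy)phenoxy]acetate (racemic)
Conditions: K2CO3, DMF, rt
Reagents that add atoms: none
Why: Williamson ether synthesis by SN2 displacement at a doubly activated (benzylic, α-ester) bromide, where the chelated 2-phenoxide is a modest nucleophile but the electrophile is very reactive, and at room temperature carbonate should not drive the follow-up aldol closure of the product's acidic C–H onto the formyl group; the centre (future C2) is racemic.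

Step 4
Reactants: 7 methyl 2-(3,4-dimethoxyphenyl)-2-[2-formyl-5-(3-methylbut-2-enyloxy)phenoxy]acetate
Product: 8 2-(3,4-dimethoxyphenyl)-2-[2-(hydroxymethyl)-5-(3-methylbut-2-enyloxy)phenoxy]ethan-1-ol (racemic diol)
Conditions: LiAlH4, THF, 0 °C; then H2O, aq NaOH
Reagents that add atoms: none
Why: Lithium aluminium hydride reduction, chosen because no hydride would reduce the ester and spare the aldehyde, so both carbonyl groups are deliberately taken to primary alcohols in one operation while the aryl ethers, the isolated prenyl alkene and the racemic centre stay untouched.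

Step 5
Reactants: 8 2-(3,4-dimethoxyphenyl)-2-[2-(hydroxymethyl)-5-(3-methylbut-2-enyloxy)phenoxy]ethan-1-ol
Product: 9 2-[1-(3,4-dimethoxyphenyl)-2-oxoethoxy]-4-(3-methylbut-2-enyloxy)benzaldehyde (racemic dialdehyde)
Conditions: Dess–Martin periodinane (2.5 equiv), pyridine, CH2Cl2, 0 °C → rt; used at once under Ar
Reagents that add atoms: none
Why: Dess–Martin oxidation, which should convert both primary alcohols into aldehydes without over-oxidation and without a trialkylamine, so that the C–H flanked by aryl, aryloxy and formyl groups is not enolised towards a five-membered aldol closure, while pyridine buffers the acetic acid that could ionise the 2,4-dialkoxybenzylic alcohol or the prenyl ether.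

Step 6
Reactants: 9 2-[1-(3,4-dimethoxyphenyl)-2-oxoethoxy]-4-(3-methylbut-2-enyloxy)benzaldehyde
Product: 10 2-(3,4-dimethoxyphenyl)-3-hydroxy-7-(3-methylbut-2-enyloxy)chroman-4-one (racemic, mixture of 2,3-cis and 2,3-trans diastereomers)
Conditions: 2-(pentafluorophenyl)-6,7-dihydro-5H-pyrrolo[2,1-c][1,2,4]triazol-2-ium tetrafluoroborate (15 mol %), iPr2NEt (15 mol %), THF (0.02 M), rt, Ar
Reagents that add atoms: none
Why: The triazolylidene freed by the amine adds to the aryl aldehyde, proton transfer gives the enaminol (acyl anion equivalent at the future C4), this carbon attacks the tethered aliphatic formyl carbon (future C3), and collapse of the adduct releases the carbene and unveils the C4 ketone. The closest known reaction type is the carbene-catalysed intramolecular crossed benzoin of salicylaldehyde-derived α-aryloxy ketones to 3-hydroxychroman-4-ones, together with carbene-catalysed cyclisations of dialdehydes to cyclic acyloins, the acceptor here being an aldehyde instead of a ketone. Ring C closes in the 6-exo-trig mode, C4 attacking C3 with the acceptor oxygen left outside the ring. C3 is formed without reagent control, its relation to C2 being set only by the substrate and by amine-mediated equilibration towards the 2,3-trans ketol, and either outcome serves because step 7 flattens C2 and C3. The carbene must become productive at the aryl and not at the aliphatic aldehyde, since an enaminol at the latter would expel the aryloxide on C2; ortho-alkoxybenzaldehydes are the standard donors of intramolecular benzoin and Stetter reactions, aryl conjugation acidifies the carbinol C–H of their adducts, the aliphatic formyl group sits on a carbon crowded by aryl and aryloxy groups, and the electron-poor N-C6F5 catalyst belongs to the class preferred for benzoin chemistry and not to the N-mesityl class preferred for redox reactions of α-functionalised aldehydes. Ring closure over oligomerisation is secured by the six-membered tether and the dilution, and aldol closure through the acidic C2–H is held back by using no more weak amine than precatalyst.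

Step 7
Reactants: 10 2-(3,4-dimethoxyphenyl)-3-hydroxy-7-(3-methylbut-2-enyloxy)chroman-4-one
Product: 12 2-(3,4-dimethoxyphenyl)-3-hydroxy-7-(3-methylbut-2-enyloxy)-4H-chromen-4-one (achiral target), via chromane-3,4-dione 11 (not isolated)
Conditions: Cu(OAc)2·H2O (2.2 equiv), MeOH–THF, 50 °C, Ar; aq EDTA wash
Reagents that add atoms: none
Why: Copper(II) oxidation of an α-ketol to a 1,2-dione (the classical acyloin oxidation), in which two one-electron oxidations of the copper-bound enediolate give 11, whose C2–H (benzylic, next to O1 and to the C3 carbonyl) enolises at once to the aromatic 3-hydroxy-4-pyranone; the prenyl alkene is inert to Cu(II), exclusion of oxygen prevents oxygenative cleavage of the copper flavonolate, any 4-hydroxychroman-3-one isomer formed by ketol tautomerism converges on the same dione, and both stereocentres vanish.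

Compound list
1 | 2,4-dihydroxybenzaldehyde | O=Cc1ccc(O)cc1O | starting material
2 | prenyl bromide (1-bromo-3-methylbut-2-ene) | CC(C)=CCBr | starting material
3 | 2-hydroxy-4-(3-methylbut-2-enyloxy)benzaldehyde | CC(C)=CCOc1ccc(C=O)c(O)c1 | intermediate
4 | methyl 2-(3,4-dimethoxyphenyl)acetate | COC(=O)Cc1ccc(OC)c(OC)c1 | starting material
5 | [2-(3,4-dimethoxyphenyl)-1-methoxyethenyl]oxy(trimethyl)silane, E/Z mixture, not isolated | COC(O[Si](C)(C)C)=Cc1ccc(OC)c(OC)c1 | intermediate
6 | methyl 2-bromo-2-(3,4-dimethoxyphenyl)acetate, racemic | COC(=O)C(Br)c1ccc(OC)c(OC)c1 | intermediate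
7 | methyl 2-(3,4-dimethoxyphenyl)-2-[2-formyl-5-(3-methylbut-2-enyloxy)phenoxy]acetate, racemic | COC(=O)C(Oc1cc(OCC=C(C)C)ccc1C=O)c1ccc(OC)c(OC)c1 | intermediate
8 | 2-(3,4-dimethoxyphenyl)-2-[2-(hydroxymethyl)-5-(3-methylbut-2-enyloxy)phenoxy]ethan-1-ol, racemic | OCC(Oc1cc(OCC=C(C)C)ccc1CO)c1ccc(OC)c(OC)c1 | intermediate
9 | 2-[1-(3,4-dimethoxyphenyl)-2-oxoethoxy]-4-(3-methylbut-2-enyloxy)benzaldehyde, racemic | O=CC(Oc1cc(OCC=C(C)C)ccc1C=O)c1ccc(OC)c(OC)c1 | intermediate
10 | 2-(3,4-dimethoxyphenyl)-3-hydroxy-7-(3-methylbut-2-enyloxy)chroman-4-one, racemic diastereomer mixture | COc1ccc(C2Oc3cc(OCC=C(C)C)ccc3C(=O)C2O)cc1OC | intermediate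
11 | 2-(3,4-dimethoxyphenyl)-7-(3-methylbut-2-enyloxy)chromane-3,4-dione, racemic, not isolated | COc1ccc(C2Oc3cc(OCC=C(C)C)ccc3C(=O)C2=O)cc1OC | intermediate
12 | 2-(3,4-dimethoxyphenyl)-3-hydroxy-7-(3-methylbut-2-enyloxy)-4H-chromen-4-one, achiral | COc1ccc(-c2oc3cc(OCC=C(C)C)ccc3c(=O)c2O)cc1OC | target

Total steps: 7. Longest linear sequence: 6 (steps 1, 3, 4, 5, 6, 7; the branch through step 2 joins at step 3).

Steps most likely to fail

1. **Step 6.**
   - Risk: the carbene may be activated at the aliphatic instead of the aryl aldehyde, followed by expulsion of the aryloxide. The amine may induce aldol closure through the acidic C2–H, or intermolecular coupling may compete.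
   - Fallback: from 9, the same C3–C4 bond is made reductively instead of by polarity reversal. SmI2 (2.5 equiv), t-BuOH, THF, −78 °C should reduce the far more easily reduced aryl aldehyde to its ketyl. The ketyl closes onto the aliphatic aldehyde (intramolecular pinacol coupling, no base present) to give 2-(3,4-dimethoxyphenyl)-7-(3-methylbut-2-enyloxy)chromane-3,4-diol F1 (racemic diastereomer mixture).
   - Return: a double Swern oxidation of this vicinal diol (DMSO, (COCl)2, Et3N, CH2Cl2, −78 °C) rejoins the route at dione 11, which tautomerises to 12.

2. **Step 5.**
   - Risk: the new α-aryl-α-aryloxy aldehyde may enolise, with ensuing aldol closure or autoxidative loss of the formyl group. Hemiacetal formation at the half-oxidised stage may lead to over-oxidation to a lactone.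
   - Fallback: from 7, the reduce-and-reoxidise tactic is replaced by protection and partial reduction. HC(OMe)3, cat. PPTS, MeOH, rt masks the aryl aldehyde to give methyl 2-(3,4-dimethoxyphenyl)-2-[2-(dimethoxymethyl)-5-(3-methylbut-2-enyloxy)phenoxy]acetate F2. DIBAL-H (1.1 equiv), toluene, −78 °C stops at the aldehyde, as is usual for α-oxygenated esters, to give 2-(3,4-dimethoxyphenyl)-2-[2-(dimethoxymethyl)-5-(3-methylbut-2-enyloxy)phenoxy]acetaldehyde F3.
   - Return: the very labile electron-rich aryl acetal is opened with cat. PPTS in acetone–water at rt, which rejoins the route at 9 under non-oxidising, non-basic conditions.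

3. **Step 2.**
   - Risk: electrophilic bromination of the dimethoxyarene ring may compete, C-silylation may occur in place of O-silylation, and the labile benzylic bromide may solvolyse during work-up.
   - Fallback: from 4, the C–O bond is made by activating an alcohol instead of displacing a halide. KHMDS, THF, −78 °C, then 2-(phenylsulfonyl)-3-phenyloxaziridine (Davis enolate hydroxylation) gives methyl 2-(3,4-dimethoxyphenyl)-2-hydroxyacetate F4 (racemic).
   - Return: a Mitsunobu reaction of F4 with phenol 3 (PPh3, DIAD, THF, 0 °C → rt) rejoins the route at 7 and replaces steps 2 and 3.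

Further compounds
F1 | step 6 | 2-(3,4-dimethoxyphenyl)-7-(3-methylbut-2-enyloxy)chromane-3,4-diol, racemic diastereomer mixture | COc1ccc(C2Oc3cc(OCC=C(C)C)ccc3C(O)C2O)cc1OC
F2 | step 5 | methyl 2-(3,4-dimethoxyphenyl)-2-[2-(dimethoxymethyl)-5-(3-methylbut-2-enyloxy)phenoxy]acetate, racemic | COC(=O)C(Oc1cc(OCC=C(C)C)ccc1C(OC)OC)c1ccc(OC)c(OC)c1
F3 | step 5 | 2-(3,4-dimethoxyphenyl)-2-[2-(dimethoxymethyl)-5-(3-methylbut-2-enyloxy)phenoxy]acetaldehyde, racemic | O=CC(Oc1cc(OCC=C(C)C)ccc1C(OC)OC)c1ccc(OC)c(OC)c1
F4 | step 2 | methyl 2-(3,4-dimethoxyphenyl)-2-hydroxyacetate, racemic | COC(=O)C(O)c1ccc(OC)c(OC)c1
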